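## Retrosynthetic overview

1. Target 31 ⇐ nine-fold O-debenzylation ⇐ Heck union of east bromide 19 (dihydrobenzofurans B and C) with west styrene 29 (dihydrobenzofuran A); the E-stilbene is formed last.
2. Each 2,3-trans-2,3-diaryl-dihydrobenzofuran ⇐ C2–C3 bond by carbene-catalysed umpolung: the Breslow acyl anion of 4-(benzyloxy)benzaldehyde adds to an in situ ortho-quinone methide. This addition sets C3; reduction and acid ring closure in the same pot set C2 trans.
3. ortho-Quinone methide precursors ⇐ aryllithium or arylmagnesium reagent + O-Boc salicylaldehyde (Boc migration), from three bromosalicylaldehydes.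
4. Ring order: furan ring C on the resorcinol ring, then lithiation at its C4 and furan ring B (fragment union); furan ring A is made separately; all benzene rings are bought.

Assumption: the (5aS,10bR) triazolium antipode is taken to give the S-configured triaryl methine (steps 4 and 9) and the (5aR,10bS) antipode the R one (step 6); if the first run shows the opposite sense, the two antipodes are swapped.

## Route

Step 1
Reactants: 1 1,3-bis(benzyloxy)-5-bromobenzene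
Product: 2 2,4-bis(benzyloxy)-6-bromobenzaldehyde
Conditions: POCl3, DMF, 0 → 90 °C; then H2O
Reagents that add atoms: N,N-dimethylformamide, CN(C)C=O; water, O
Why: Vilsmeier–Haack formylation goes to the ring position para to one benzyloxy group and ortho to the other (between OBn and Br), the usual site for 5-substituted resorcinol diethers.

Step 2
Reactants: 2 2,4-bis(benzyloxy)-6-bromobenzaldehyde
Product: 3 4-(benzyloxy)-2-bromo-6-hydroxybenzaldehyde
Conditions: BCl3 (1.1 equiv), CH2Cl2, −78 → 0 °C; then H2O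
Reagents that add atoms: none
Why: Chelation-controlled Lewis-acid O-debenzylation: BCl3 bound to the aldehyde oxygen cleaves only the ortho benzyl ether and leaves the para ether and the bromide alone.

Step 3
Reactants: 3 4-(benzyloxy)-2-bromo-6-hydroxybenzaldehyde; 1 1,3-bis(benzyloxy)-5-bromobenzene
Product: 6 [4-(benzyloxy)-2-bromo-6-hydroxyphenyl][3,5-bis(benzyloxy)phenyl]methyl tert-butyl carbonate (racemic), via O-Boc aldehyde 4 (not isolated), via aryllithium 5 (not isolated)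
Conditions: 3: NaH, THF, 0 °C, then Boc2O, rt; 1: n-BuLi, THF, −78 °C; combine at −78 °C, 1 h; AcOH, −78 °C
Reagents that add atoms: di-tert-butyl dicarbonate, CC(C)(C)OC(=O)OC(=O)OC(C)(C)C
Why: Bromine–lithium exchange and 1,2-addition of the aryllithium to the O-Boc salicylaldehyde are followed by fast anionic O-to-O Boc migration to the new alkoxide, and cold protonation gives the phenol/benzylic carbonate as a latent ortho-quinone methide; the carbinol centre is racemic and becomes sp2 in step 4.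

Step 4
Reactants: 6 [4-(benzyloxy)-2-bromo-6-hydroxyphenyl][3,5-bis(benzyloxy)phenyl]methyl tert-butyl carbonate (racemic); 7 4-(benzyloxy)benzaldehyde
Product: 11 (2S,3S)-6-(benzyloxy)-2-[4-(benzyloxy)phenyl]-3-[3,5-bis(benzyloxy)phenyl]-4-bromo-2,3-dihydro-1-benzofuran, via ortho-quinone methide 8 (not isolated), via ketone 9 (not isolated), via alcohol 10 (not isolated)
Conditions: (5aS,10bR)-2-(pentafluorophenyl)-5a,10b-dihydro-4H,6H-indeno[2,1-b][1,2,4]triazolo[4,3-d][1,4]oxazin-2-ium tetrafluoroborate (15 mol %), i-Pr2NEt (30 mol %), 4 Å MS, THF, 0 °C → rt; then MeOH, CeCl3·7H2O, NaBH4, −40 → 0 °C; then HCl (4 M in dioxane), 0 °C → rt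
Reagents that add atoms: none
Why: Proposed new method: catalytic base expels tert-butyl carbonate from the phenoxide of 6 to give ortho-quinone methide 8, and the chiral triazolylidene turns aldehyde 7 into its Breslow intermediate, an acyl anion equivalent that adds face-selectively to the electrophilic methide carbon (Stetter-type 1,4-hydroacylation; closest known reaction types are the carbene-catalysed 1,6-hydroacylation of para-quinone methides, enantioselective intermolecular Stetter reactions and carbene homoenolate additions to in situ ortho-quinone methides), which sets the methine of 9 as S; cerium-buffered borohydride reduction before any base or acid can epimerise 9 or dehydrate it to a benzofuran, then acid ionisation of the 4-alkoxybenzylic alcohol 10 and 5-exo capture by the phenol, give the favoured 2,3-trans ring, so C2 follows from C3.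

Step 5
Reactants: 11 (2S,3S)-6-(benzyloxy)-2-[4-(benzyloxy)phenyl]-3-[3,5-bis(benzyloxy)phenyl]-4-bromo-2,3-dihydro-1-benzofuran; 12 4-bromo-2-hydroxybenzaldehyde
Product: 15 {(2S,3S)-6-(benzyloxy)-2-[4-(benzyloxy)phenyl]-3-[3,5-bis(benzyloxy)phenyl]-2,3-dihydro-1-benzofuran-4-yl}(4-bromo-2-hydroxyphenyl)methyl tert-butyl carbonate (both carbinol epimers), via O-Boc aldehyde 13 (not isolated), via aryllithium 14 (not isolated)
Conditions: 11: n-BuLi (1.05 equiv), THF, −78 °C; 12: NaH, THF, 0 °C, then Boc2O, rt; add 13 (1.2 equiv) to 14 at −78 °C, 1 h; AcOH, −78 °C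
Reagents that add atoms: di-tert-butyl dicarbonate, CC(C)(C)OC(=O)OC(=O)OC(C)(C)C
Why: Bromine–lithium exchange at −78 °C is faster than any benzylic deprotonation, the hindered aryllithium adds to the activated O-Boc aldehyde and the Boc group migrates to the alkoxide as in step 3; the new carbinol centre is a mixture that is erased in step 6 and the (2S,3S) centres are untouched.

Step 6
Reactants: 15 {(2S,3S)-6-(benzyloxy)-2-[4-(benzyloxy)phenyl]-3-[3,5-bis(benzyloxy)phenyl]-2,3-dihydro-1-benzofuran-4-yl}(4-bromo-2-hydroxyphenyl)methyl tert-butyl carbonate (both carbinol epimers); 7 4-(benzyloxy)benzaldehyde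
Product: 19 (2R,3R)-3-{(2S,3S)-6-(benzyloxy)-2-[4-(benzyloxy)phenyl]-3-[3,5-bis(benzyloxy)phenyl]-2,3-dihydro-1-benzofuran-4-yl}-2-[4-(benzyloxy)phenyl]-6-bromo-2,3-dihydro-1-benzofuran, via ortho-quinone methide 16 (not isolated), via ketone 17 (not isolated), via alcohol 18 (not isolated)
Conditions: (5aR,10bS)-2-(pentafluorophenyl)-5a,10b-dihydro-4H,6H-indeno[2,1-b][1,2,4]triazolo[4,3-d][1,4]oxazin-2-ium tetrafluoroborate (20 mol %), i-Pr2NEt (30 mol %), 4 Å MS, THF, 0 °C → rt; then MeOH, CeCl3·7H2O, NaBH4, −40 → 0 °C; then HCl (4 M in dioxane), 0 °C, short contact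
Reagents that add atoms: none
Why: Proposed new method: the same carbene-catalysed Stetter-type 1,4-hydroacylation of an in situ ortho-quinone methide as in step 4 (closest known reaction types: 1,6-hydroacylation of para-quinone methides and enantioselective intermolecular Stetter reactions), run with the antipodal catalyst so that reagent control sets the new methine R against the remote (2S,3S) unit, after which borohydride reduction and kinetically fast 5-exo capture of the 4-alkoxybenzylic cation by the phenol close the trans ring B ahead of a seven-membered Friedel–Crafts closure onto the dibenzyloxyphenyl ring.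

Step 7
Reactants: 20 5-bromo-2,3-dihydroxybenzaldehyde
Product: 21 3-(benzyloxy)-5-bromo-2-hydroxybenzaldehyde
Conditions: NaH (2.2 equiv), DMSO, rt; BnBr (1.0 equiv); aq. HCl
Reagents that add atoms: benzyl bromide, BrCc1ccccc1
Why: Williamson etherification of the dianion: the 3-phenoxide is not conjugated with the aldehyde and is the more nucleophilic oxygen, so one equivalent of benzyl bromide alkylates O3 selectively.

Step 8
Reactants: 21 3-(benzyloxy)-5-bromo-2-hydroxybenzaldehyde; 1 1,3-bis(benzyloxy)-5-bromobenzene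
Product: 24 [3-(benzyloxy)-5-bromo-2-hydroxyphenyl][3,5-bis(benzyloxy)phenyl]methyl tert-butyl carbonate (racemic), via O-Boc aldehyde 22 (not isolated), via arylmagnesium bromide 23 (not isolated)
Conditions: 21: NaH, THF, 0 °C, then Boc2O, rt; 1: Mg turnings, I2 (cat.), THF, 50 °C; add 23 (1.0 equiv) to 22 at −78 °C, 2 h; AcOH, −78 °C
Reagents that add atoms: di-tert-butyl dicarbonate, CC(C)(C)OC(=O)OC(=O)OC(C)(C)C
Why: Grignard 1,2-addition to the O-Boc salicylaldehyde (the arylmagnesium reagent does not exchange with the ring bromide of 22) is followed by anionic O-to-O Boc migration to the magnesium alkoxide, and the acetic acid quench at −78 °C protonates the phenoxide before it can expel tert-butyl carbonate, which leaves the latent ortho-quinone methide; the racemic carbinol centre is erased in step 9.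

Step 9
Reactants: 24 [3-(benzyloxy)-5-bromo-2-hydroxyphenyl][3,5-bis(benzyloxy)phenyl]methyl tert-butyl carbonate (racemic); 7 4-(benzyloxy)benzaldehyde
Product: 28 (2S,3S)-7-(benzyloxy)-2-[4-(benzyloxy)phenyl]-3-[3,5-bis(benzyloxy)phenyl]-5-bromo-2,3-dihydro-1-benzofuran, via ortho-quinone methide 25 (not isolated), via ketone 26 (not isolated), via alcohol 27 (not isolated)
Conditions: (5aS,10bR)-2-(pentafluorophenyl)-5a,10b-dihydro-4H,6H-indeno[2,1-b][1,2,4]triazolo[4,3-d][1,4]oxazin-2-ium tetrafluoroborate (15 mol %), i-Pr2NEt (30 mol %), 4 Å MS, THF, 0 °C → rt; then MeOH, CeCl3·7H2O, NaBH4, −40 → 0 °C; then HCl (4 M in dioxane), 0 °C → rt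
Reagents that add atoms: none
Why: Proposed new method: the carbene-catalysed Stetter-type 1,4-hydroacylation of ortho-quinone methide 25 by the Breslow acyl anion of 7 (closest known reaction types as in step 4) sets the methine of 26 as S, and reduction followed by acid-mediated 5-exo etherification through the 4-alkoxybenzylic cation gives the trans ring A with C2 set by C3.

Step 10
Reactants: 28 (2S,3S)-7-(benzyloxy)-2-[4-(benzyloxy)phenyl]-3-[3,5-bis(benzyloxy)phenyl]-5-bromo-2,3-dihydro-1-benzofuran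
Product: 29 (2S,3S)-7-(benzyloxy)-2-[4-(benzyloxy)phenyl]-3-[3,5-bis(benzyloxy)phenyl]-5-ethenyl-2,3-dihydro-1-benzofuran
Conditions: vinylboronic acid pinacol ester, PdCl2(dppf) (5 mol %), K2CO3, dioxane/H2O, 80 °C
Reagents that add atoms: 2-ethenyl-4,4,5,5-tetramethyl-1,3,2-dioxaborolane, C=CB1OC(C)(C)C(C)(C)O1
Why: Suzuki–Miyaura vinylation of the aryl bromide under mild base; no stereocentre is involved.

Step 11
Reactants: 19 (2R,3R)-3-{(2S,3S)-6-(benzyloxy)-2-[4-(benzyloxy)phenyl]-3-[3,5-bis(benzyloxy)phenyl]-2,3-dihydro-1-benzofuran-4-yl}-2-[4-(benzyloxy)phenyl]-6-bromo-2,3-dihydro-1-benzofuran; 29 (2S,3S)-7-(benzyloxy)-2-[4-(benzyloxy)phenyl]-3-[3,5-bis(benzyloxy)phenyl]-5-ethenyl-2,3-dihydro-1-benzofuran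
Product: 30 (2S,3S)-7-(benzyloxy)-2-[4-(benzyloxy)phenyl]-3-[3,5-bis(benzyloxy)phenyl]-5-[(E)-2-{(2R,3R)-3-[(2S,3S)-6-(benzyloxy)-2-[4-(benzyloxy)phenyl]-3-[3,5-bis(benzyloxy)phenyl]-2,3-dihydro-1-benzofuran-4-yl]-2-[4-(benzyloxy)phenyl]-2,3-dihydro-1-benzofuran-6-yl}ethenyl]-2,3-dihydro-1-benzofuran
Conditions: Pd(OAc)2 (5 mol %), P(o-tol)3 (10 mol %), Et3N, DMF, 100 °C
Reagents that add atoms: none
Why: Mizoroki–Heck reaction: oxidative addition of the aryl bromide to zerovalent palladium, syn insertion at the terminal styrene carbon and syn β-hydride elimination give the E-stilbene; the six stereocentres are not touched.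

Step 12
Reactants: 30 (2S,3S)-7-(benzyloxy)-2-[4-(benzyloxy)phenyl]-3-[3,5-bis(benzyloxy)phenyl]-5-[(E)-2-{(2R,3R)-3-[(2S,3S)-6-(benzyloxy)-2-[4-(benzyloxy)phenyl]-3-[3,5-bis(benzyloxy)phenyl]-2,3-dihydro-1-benzofuran-4-yl]-2-[4-(benzyloxy)phenyl]-2,3-dihydro-1-benzofuran-6-yl}ethenyl]-2,3-dihydro-1-benzofuran
Product: 31 (2S,3S)-3-(3,5-dihydroxyphenyl)-5-[(E)-2-{(2R,3R)-3-[(2S,3S)-3-(3,5-dihydroxyphenyl)-6-hydroxy-2-(4-hydroxyphenyl)-2,3-dihydro-1-benzofuran-4-yl]-2-(4-hydroxyphenyl)-2,3-dihydro-1-benzofuran-6-yl}ethenyl]-2-(4-hydroxyphenyl)-2,3-dihydro-1-benzofuran-7-ol (CNP0265934.1)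
Conditions: BCl3 (30 equiv), pentamethylbenzene (30 equiv), CH2Cl2, −78 °C; then MeOH/H2O
Reagents that add atoms: none
Why: Lewis-acid O-debenzylation with pentamethylbenzene as a non-basic benzyl-cation scavenger removes all nine benzyl ethers at −78 °C without reducing the alkene or ionising the dihydrobenzofuran C2–O bonds.

## Compound list

1 | 1,3-bis(benzyloxy)-5-bromobenzene | Brc1cc(OCc2ccccc2)cc(OCc2ccccc2)c1 | starting material
2 | 2,4-bis(benzyloxy)-6-bromobenzaldehyde | O=Cc1c(Br)cc(OCc2ccccc2)cc1OCc1ccccc1 | intermediate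
3 | 4-(benzyloxy)-2-bromo-6-hydroxybenzaldehyde | O=Cc1c(O)cc(OCc2ccccc2)cc1Br | intermediate
4 | 5-(benzyloxy)-3-bromo-2-formylphenyl tert-butyl carbonate | O=Cc1c(Br)cc(OCc2ccccc2)cc1OC(=O)OC(C)(C)C | intermediate
5 | [3,5-bis(benzyloxy)phenyl]lithium | [Li]c1cc(OCc2ccccc2)cc(OCc2ccccc2)c1 | intermediate
6 | [4-(benzyloxy)-2-bromo-6-hydroxyphenyl][3,5-bis(benzyloxy)phenyl]methyl tert-butyl carbonate (racemic) | CC(C)(C)OC(=O)OC(c1cc(OCc2ccccc2)cc(OCc2ccccc2)c1)c1c(O)cc(OCc2ccccc2)cc1Br | intermediate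
7 | 4-(benzyloxy)benzaldehyde | O=Cc1ccc(OCc2ccccc2)cc1 | starting material
8 | 5-(benzyloxy)-2-{[3,5-bis(benzyloxy)phenyl]methylidene}-3-bromocyclohexa-3,5-dien-1-one | O=C1C=C(OCc2ccccc2)C=C(Br)C1=Cc1cc(OCc2ccccc2)cc(OCc2ccccc2)c1 | intermediate
9 | (2S)-2-[4-(benzyloxy)-2-bromo-6-hydroxyphenyl]-1-[4-(benzyloxy)phenyl]-2-[3,5-bis(benzyloxy)phenyl]ethan-1-one | Oc1cc(OCc2ccccc2)cc(Br)c1[C@H](c1cc(OCc2ccccc2)cc(OCc2ccccc2)c1)C(=O)c1ccc(OCc2ccccc2)cc1 | intermediate
10 | (2S)-2-[4-(benzyloxy)-2-bromo-6-hydroxyphenyl]-1-[4-(benzyloxy)phenyl]-2-[3,5-bis(benzyloxy)phenyl]ethan-1-ol (both C1 epimers) | Oc1cc(OCc2ccccc2)cc(Br)c1[C@H](c1cc(OCc2ccccc2)cc(OCc2ccccc2)c1)C(O)c1ccc(OCc2ccccc2)cc1 | intermediate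
11 | (2S,3S)-6-(benzyloxy)-2-[4-(benzyloxy)phenyl]-3-[3,5-bis(benzyloxy)phenyl]-4-bromo-2,3-dihydro-1-benzofuran | Brc1cc(OCc2ccccc2)cc2c1[C@H](c1cc(OCc3ccccc3)cc(OCc3ccccc3)c1)[C@@H](c1ccc(OCc3ccccc3)cc1)O2 | intermediate
12 | 4-bromo-2-hydroxybenzaldehyde | O=Cc1ccc(Br)cc1O | starting material
13 | 5-bromo-2-formylphenyl tert-butyl carbonate | O=Cc1ccc(Br)cc1OC(=O)OC(C)(C)C | intermediate
14 | {(2S,3S)-6-(benzyloxy)-2-[4-(benzyloxy)phenyl]-3-[3,5-bis(benzyloxy)phenyl]-2,3-dihydro-1-benzofuran-4-yl}lithium | [Li]c1cc(OCc2ccccc2)cc2c1[C@H](c1cc(OCc3ccccc3)cc(OCc3ccccc3)c1)[C@@H](c1ccc(OCc3ccccc3)cc1)O2 | intermediate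
15 | {(2S,3S)-6-(benzyloxy)-2-[4-(benzyloxy)phenyl]-3-[3,5-bis(benzyloxy)phenyl]-2,3-dihydro-1-benzofuran-4-yl}(4-bromo-2-hydroxyphenyl)methyl tert-butyl carbonate (both carbinol epimers) | CC(C)(C)OC(=O)OC(c1ccc(Br)cc1O)c1cc(OCc2ccccc2)cc2c1[C@H](c1cc(OCc3ccccc3)cc(OCc3ccccc3)c1)[C@@H](c1ccc(OCc3ccccc3)cc1)O2 | intermediate
16 | 6-({(2S,3S)-6-(benzyloxy)-2-[4-(benzyloxy)phenyl]-3-[3,5-bis(benzyloxy)phenyl]-2,3-dihydro-1-benzofuran-4-yl}methylidene)-3-bromocyclohexa-2,4-dien-1-one | O=C1C=C(Br)C=CC1=Cc1cc(OCc2ccccc2)cc2c1[C@H](c1cc(OCc3ccccc3)cc(OCc3ccccc3)c1)[C@@H](c1ccc(OCc3ccccc3)cc1)O2 | intermediate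
17 | (2R)-2-{(2S,3S)-6-(benzyloxy)-2-[4-(benzyloxy)phenyl]-3-[3,5-bis(benzyloxy)phenyl]-2,3-dihydro-1-benzofuran-4-yl}-1-[4-(benzyloxy)phenyl]-2-(4-bromo-2-hydroxyphenyl)ethan-1-one | O=C(c1ccc(OCc2ccccc2)cc1)[C@@H](c1ccc(Br)cc1O)c1cc(OCc2ccccc2)cc2c1[C@H](c1cc(OCc3ccccc3)cc(OCc3ccccc3)c1)[C@@H](c1ccc(OCc3ccccc3)cc1)O2 | intermediate
18 | (2R)-2-{(2S,3S)-6-(benzyloxy)-2-[4-(benzyloxy)phenyl]-3-[3,5-bis(benzyloxy)phenyl]-2,3-dihydro-1-benzofuran-4-yl}-1-[4-(benzyloxy)phenyl]-2-(4-bromo-2-hydroxyphenyl)ethan-1-ol (both C1 epimers) | OC(c1ccc(OCc2ccccc2)cc1)[C@@H](c1ccc(Br)cc1O)c1cc(OCc2ccccc2)cc2c1[C@H](c1cc(OCc3ccccc3)cc(OCc3ccccc3)c1)[C@@H](c1ccc(OCc3ccccc3)cc1)O2 | intermediate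
19 | (2R,3R)-3-{(2S,3S)-6-(benzyloxy)-2-[4-(benzyloxy)phenyl]-3-[3,5-bis(benzyloxy)phenyl]-2,3-dihydro-1-benzofuran-4-yl}-2-[4-(benzyloxy)phenyl]-6-bromo-2,3-dihydro-1-benzofuran | Brc1ccc2c(c1)O[C@@H](c1ccc(OCc3ccccc3)cc1)[C@@H]2c1cc(OCc2ccccc2)cc2c1[C@H](c1cc(OCc3ccccc3)cc(OCc3ccccc3)c1)[C@@H](c1ccc(OCc3ccccc3)cc1)O2 | intermediate
20 | 5-bromo-2,3-dihydroxybenzaldehyde | O=Cc1cc(Br)cc(O)c1O | starting material
21 | 3-(benzyloxy)-5-bromo-2-hydroxybenzaldehyde | O=Cc1cc(Br)cc(OCc2ccccc2)c1O | intermediate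
22 | 2-(benzyloxy)-4-bromo-6-formylphenyl tert-butyl carbonate | O=Cc1cc(Br)cc(OCc2ccccc2)c1OC(=O)OC(C)(C)C | intermediate
23 | [3,5-bis(benzyloxy)phenyl]magnesium bromide | Br[Mg]c1cc(OCc2ccccc2)cc(OCc2ccccc2)c1 | intermediate
24 | [3-(benzyloxy)-5-bromo-2-hydroxyphenyl][3,5-bis(benzyloxy)phenyl]methyl tert-butyl carbonate (racemic) | CC(C)(C)OC(=O)OC(c1cc(OCc2ccccc2)cc(OCc2ccccc2)c1)c1cc(Br)cc(OCc2ccccc2)c1O | intermediate
25 | 2-(benzyloxy)-6-{[3,5-bis(benzyloxy)phenyl]methylidene}-4-bromocyclohexa-2,4-dien-1-one | O=C1C(OCc2ccccc2)=CC(Br)=CC1=Cc1cc(OCc2ccccc2)cc(OCc2ccccc2)c1 | intermediate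
26 | (2S)-2-[3-(benzyloxy)-5-bromo-2-hydroxyphenyl]-1-[4-(benzyloxy)phenyl]-2-[3,5-bis(benzyloxy)phenyl]ethan-1-one | Oc1c(OCc2ccccc2)cc(Br)cc1[C@@H](C(=O)c1ccc(OCc2ccccc2)cc1)c1cc(OCc2ccccc2)cc(OCc2ccccc2)c1 | intermediate
27 | (2S)-2-[3-(benzyloxy)-5-bromo-2-hydroxyphenyl]-1-[4-(benzyloxy)phenyl]-2-[3,5-bis(benzyloxy)phenyl]ethan-1-ol (both C1 epimers) | Oc1c(OCc2ccccc2)cc(Br)cc1[C@@H](C(O)c1ccc(OCc2ccccc2)cc1)c1cc(OCc2ccccc2)cc(OCc2ccccc2)c1 | intermediate
28 | (2S,3S)-7-(benzyloxy)-2-[4-(benzyloxy)phenyl]-3-[3,5-bis(benzyloxy)phenyl]-5-bromo-2,3-dihydro-1-benzofuran | c1ccccc1COc1ccc([C@H]2Oc3c(OCc4ccccc4)cc(Br)cc3[C@@H]2c2cc(OCc3ccccc3)cc(OCc3ccccc3)c2)cc1 | intermediate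
29 | (2S,3S)-7-(benzyloxy)-2-[4-(benzyloxy)phenyl]-3-[3,5-bis(benzyloxy)phenyl]-5-ethenyl-2,3-dihydro-1-benzofuran | c1ccccc1COc1ccc([C@H]2Oc3c(OCc4ccccc4)cc(C=C)cc3[C@@H]2c2cc(OCc3ccccc3)cc(OCc3ccccc3)c2)cc1 | intermediate
30 | (2S,3S)-7-(benzyloxy)-2-[4-(benzyloxy)phenyl]-3-[3,5-bis(benzyloxy)phenyl]-5-[(E)-2-{(2R,3R)-3-[(2S,3S)-6-(benzyloxy)-2-[4-(benzyloxy)phenyl]-3-[3,5-bis(benzyloxy)phenyl]-2,3-dihydro-1-benzofuran-4-yl]-2-[4-(benzyloxy)phenyl]-2,3-dihydro-1-benzofuran-6-yl}ethenyl]-2,3-dihydro-1-benzofuran | c1ccccc1COc1ccc([C@H]2Oc3c(OCc4ccccc4)cc(/C=C/c4ccc5c(c4)O[C@@H](c4ccc(OCc6ccccc6)cc4)[C@@H]5c4cc(OCc5ccccc5)cc5c4[C@H](c4cc(OCc6ccccc6)cc(OCc6ccccc6)c4)[C@@H](c4ccc(OCc6ccccc6)cc4)O5)cc3[C@@H]2c2cc(OCc3ccccc3)cc(OCc3ccccc3)c2)cc1 | intermediate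
31 | (2S,3S)-3-(3,5-dihydroxyphenyl)-5-[(E)-2-{(2R,3R)-3-[(2S,3S)-3-(3,5-dihydroxyphenyl)-6-hydroxy-2-(4-hydroxyphenyl)-2,3-dihydro-1-benzofuran-4-yl]-2-(4-hydroxyphenyl)-2,3-dihydro-1-benzofuran-6-yl}ethenyl]-2-(4-hydroxyphenyl)-2,3-dihydro-1-benzofuran-7-ol | Oc1ccc([C@H]2Oc3c(O)cc(/C=C/c4ccc5c(c4)O[C@@H](c4ccc(O)cc4)[C@@H]5c4cc(O)cc5c4[C@H](c4cc(O)cc(O)c4)[C@@H](c4ccc(O)cc4)O5)cc3[C@@H]2c2cc(O)cc(O)c2)cc1 | target

## Step count and risks

Total steps: 12. Longest linear sequence: 8 steps (1, 2, 3, 4, 5, 6, 11, 12).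

**Step 4** (the first use of the key reaction; step 9 carries the same risk). The enantioselective carbene-catalysed hydroacylation of an in situ ortho-quinone methide is unproven: facial selectivity may be low, or ketone 9 may epimerise before it is reduced. The fallback sets out from carbonate 6 and comes back at 11, and it avoids the ketone altogether. Commercial 4-(benzyloxy)benzyl bromide, enantiopure trans-2,5-dimethylthiolane and NaBF4 give the sulfonium salt trans-1-{[4-(benzyloxy)phenyl]methyl}-2,5-dimethylthiolan-1-ium tetrafluoroborate F1. With K2CO3 in CH2Cl2 at −20 °C, 6 gives ortho-quinone methide 8 and F1 gives its benzylic ylide. The ylide carbon adds to the methide carbon and the phenoxide displaces the sulfide in a formal [4+1] annulation that gives the trans ring of 11 directly. The sulfide antipode is chosen by the sense of induction found.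

**Step 6** (the key reaction on the hindered, already chiral substrate). The catalyst may be mismatched with the (2S,3S) unit, the bulky methide may react slowly, and the cation may close onto the neighbouring dibenzyloxyphenyl ring. The fallback sets out from 15 and comes back at alcohol 18. An achiral carbene from 3-benzyl-5-(2-hydroxyethyl)-4-methylthiazolium chloride and Et3N in THF couples 15 with 7 to give the ketone 2-{(2S,3S)-6-(benzyloxy)-2-[4-(benzyloxy)phenyl]-3-[3,5-bis(benzyloxy)phenyl]-2,3-dihydro-1-benzofuran-4-yl}-1-[4-(benzyloxy)phenyl]-2-(4-bromo-2-hydroxyphenyl)ethan-1-one (mixture of C2 epimers) F2. The labile centre is then set in the reduction instead of the C–C bond formation: transfer hydrogenation with dynamic kinetic resolution (RuCl(p-cymene)(TsDPEN) as the enantiomer giving the (2R) alcohol, t-BuOK, 2-propanol, rt) equilibrates the two epimers through the phenoxide-stabilised enolate and reduces one faster. This gives alcohol 18, which is closed with HCl as in the last stage of step 6. Any epimer left over is a diastereomer of 19 and is removed by chromatography.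

**Step 12** (nine benzyl ethers removed at once on the largest, most acid-sensitive compound). Incomplete cleavage or acid-induced ring opening or Friedel–Crafts reactions of the stilbene-linked polyphenol are possible. The fallback sets out from 28 and 19 and comes back at 31, with the deprotection done on the smaller halves before the union. BCl3 and pentamethylbenzene in CH2Cl2 at −78 °C convert 28 into (2S,3S)-5-bromo-3-(3,5-dihydroxyphenyl)-2-(4-hydroxyphenyl)-2,3-dihydro-1-benzofuran-7-ol F3, and convert 19 into (2S,3S)-4-[(2R,3R)-6-bromo-2-(4-hydroxyphenyl)-2,3-dihydro-1-benzofuran-3-yl]-3-(3,5-dihydroxyphenyl)-2-(4-hydroxyphenyl)-2,3-dihydro-1-benzofuran-6-ol F4. F3 is vinylated under the conditions of step 10 to (2S,3S)-3-(3,5-dihydroxyphenyl)-5-ethenyl-2-(4-hydroxyphenyl)-2,3-dihydro-1-benzofuran-7-ol F5. A Heck coupling of F4 with F5 (Pd(OAc)2, P(o-tol)3, Et3N, DMF, 90 °C), which tolerates free phenols, gives 31 directly.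

## Further compounds

F1 | step 4 | trans-1-{[4-(benzyloxy)phenyl]methyl}-2,5-dimethylthiolan-1-ium tetrafluoroborate (one enantiomer, drawn without stereodescriptors) | CC1CCC(C)[S+]1Cc1ccc(OCc2ccccc2)cc1.F[B-](F)(F)F
F2 | step 6 | 2-{(2S,3S)-6-(benzyloxy)-2-[4-(benzyloxy)phenyl]-3-[3,5-bis(benzyloxy)phenyl]-2,3-dihydro-1-benzofuran-4-yl}-1-[4-(benzyloxy)phenyl]-2-(4-bromo-2-hydroxyphenyl)ethan-1-one (mixture of C2 epimers) | O=C(c1ccc(OCc2ccccc2)cc1)C(c1ccc(Br)cc1O)c1cc(OCc2ccccc2)cc2c1[C@H](c1cc(OCc3ccccc3)cc(OCc3ccccc3)c1)[C@@H](c1ccc(OCc3ccccc3)cc1)O2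
F3 | step 12 | (2S,3S)-5-bromo-3-(3,5-dihydroxyphenyl)-2-(4-hydroxyphenyl)-2,3-dihydro-1-benzofuran-7-ol | Oc1ccc([C@H]2Oc3c(O)cc(Br)cc3[C@@H]2c2cc(O)cc(O)c2)cc1
F4 | step 12 | (2S,3S)-4-[(2R,3R)-6-bromo-2-(4-hydroxyphenyl)-2,3-dihydro-1-benzofuran-3-yl]-3-(3,5-dihydroxyphenyl)-2-(4-hydroxyphenyl)-2,3-dihydro-1-benzofuran-6-ol | Brc1ccc2c(c1)O[C@@H](c1ccc(O)cc1)[C@@H]2c1cc(O)cc2c1[C@H](c1cc(O)cc(O)c1)[C@@H](c1ccc(O)cc1)O2
F5 | step 12 | (2S,3S)-3-(3,5-dihydroxyphenyl)-5-ethenyl-2-(4-hydroxyphenyl)-2,3-dihydro-1-benzofuran-7-ol | Oc1ccc([C@H]2Oc3c(O)cc(C=C)cc3[C@@H]2c2cc(O)cc(O)c2)cc1
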